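Remark on the chemistry: the target has no stereogenic element, so no configuration has to be set. The aryl iodanes 13, 15 and 18 are drawn covalently and the iodonium salt 16 as an ion pair.

## Analysis of the target

The target is a depside, two benzene rings (ring A and ring B) joined only through an ester, with no fused ring and no stereocenter, so every selectivity issue is one of chemo- and regiocontrol. Ring A is a 2,4-dimethoxy-6-(2-oxoheptyl)benzoyl unit whose carboxyl carbon on C1 is wedged between the C2 methoxy group and the C6 side chain. Ring B is a 2-methoxy-6-pentylbenzoic acid that carries the ester oxygen on C4 and keeps a free carboxylic acid on C1, so two carboxyl groups have to be told apart. The sensitive groups are the aryl ester, which behaves as an active ester toward bases and nucleophiles, and the ArCH2C(=O) unit of ring A, whose enol oxygen can close a six-membered lactone (an isocoumarin) onto the ester carbonyl and expel ring B as a phenoxide. The same closure would intercept any activated derivative of the ring A acid, which is crowded and electron-rich besides, so forming the depside by acylation of a ring B phenol is the hard part. The plan rests on where the ester oxygen sits: on ring B C4, para to the C1 carboxyl and flanked only by C3-H and C5-H. That carbon is electron-poor and unencumbered, can be reached selectively in a ring B precursor because it is the only C-H without an ortho neighbour, and is well suited to be transferred from trivalent iodine to the ring A carboxylate.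

## Retrosynthetic reasoning

Target 20 to 19. The last disconnection is the O-tert-butyl bond of the ring B carboxyl. While the depside bond is made, ring B must not offer a second carboxylate, and the mask must come off without base or nucleophile, since either would cleave the aryl ester or trigger lactonisation. A tert-butyl ester removed by anhydrous acid meets both needs.

19 to 6 and 16. The bond cut is the one between the ester oxygen and ring B C4, not the acyl C-O bond. Cutting at the acyl carbon would call for an activated form of the crowded ring A acid next to an enolisable ketone. Cutting at the aryl carbon makes acid 6 the nucleophile, which only has to be deprotonated to 17, and makes ring B the electrophile as the aryl(2,4,6-trimethoxyphenyl)iodonium tosylate 16. The forward reaction, which passes through 18, must deliver the ring B aryl group and not the trimethoxyphenyl group, and must arylate oxygen while the ketone stays un-ionised.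

16 to 13 and 14, and 13 to 12. The iodine-carbon bond to the trimethoxyphenyl ligand is cut next, giving the diacetoxyiodoarene 13 and the arene 14, and 13 comes from aryl iodide 12 by oxidation. A hot one-pot oxidation in the presence of a sulfonic acid would endanger the tert-butyl ester. Oxidation in a weak carboxylic acid is therefore separated from a brief, cold exchange to the hydroxy(tosyloxy)iodoarene 15, which 14 captures at once.

12 to 11 to 10. The C4-I bond is traced to the C4-B bond of boronate 11 and this to the C4-H bond of 10. Electrophilic halogenation of 10 would go ortho and para to the methoxy and pentyl groups, that is to C3 and C5. C4 is meta to both donors but is the only C-H without an ortho neighbour, so a sterically governed C-H borylation reaches it, and ipso exchange of boron for iodine fixes the position.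

10 to 9 to 7. The ester is taken back to acid 9, to be formed by O-alkylation so that the crowded acyl carbon is not involved. The pentyl chain is cut between its first and second carbon, which leads to the benzylic dianion 8 of the simple toluic acid 7 and an alkylating agent that supplies the remaining four carbons.

6 to 5 to 3 and 2, and 2 to 1. In ring A the bond between the benzylic carbon and the ketone carbonyl is cut. This gives the lateral anion 4 of toluate 3 and the N-methoxy-N-methylamide 2, made from acid chloride 1. The amide stops the addition at the ketone stage and keeps the acidic product masked as a chelate until the quench. Hydrolysis of methyl ester 5 then frees acid 6.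

## Alternatives that were turned down

Alternative 1: Ring B would be built by cycloaddition instead of being functionalised. The ring B bonds C1-C2 and C5-C6 are disconnected to 1,1-dimethoxy-3-(trimethylsilyloxy)buta-1,3-diene A2 and benzyl oct-2-ynoate A3. In the forward step the nucleophilic terminus of A2 adds to the pentyl-bearing alkyne carbon of A3 and the acetal carbon to the ester-bearing one. Loss of one acetal methoxy group and desilylation then aromatise the adduct to benzyl 4-hydroxy-2-methoxy-6-pentylbenzoate A1.
- For: the oxygenation pattern is fixed by the diene, and A1 arrives in one step. On step count for ring B this is stronger than the six steps used here to reach 16.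
- Against: as a 3-alkyl ynoate, A3 is a sluggish dienophile and would need temperatures at which the silyl ketene acetal diene A2 is fragile.
- Against, and decisive: A1 is a phenol, so the depside bond would still have to be made by activating the carboxyl of 6. That is the operation which the flanking groups hinder and which the ketone diverts into 6,8-dimethoxy-3-pentyl-1H-isochromen-1-one A4.
- Comparison: masking the ketone to block closure to A4 would add steps and an acidic deprotection beside an aryl ester. The chosen strategy spends more steps on ring B but forms the ester without an acyl electrophile.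

Alternative 2: Ring A would be formed last, by the biomimetic route. The ring A bond C1-C6 is disconnected, giving the open-chain benzyl 2-methoxy-6-pentyl-4-{[3,5,7-trioxo-8-(2-pentyl-1,3-dioxolan-2-yl)octanoyl]oxy}benzoate A6, in which the depside ester already exists. Forward, C2 of the chain adds to the C7 ketone, and dehydration and enolisation give benzyl 4-({2,4-dihydroxy-6-[(2-pentyl-1,3-dioxolan-2-yl)methyl]benzoyl}oxy)-2-methoxy-6-pentylbenzoate A5.
- For: the ester is made on an unhindered acyl fragment before ring A exists, and no hypervalent iodine chemistry is needed. On that point it is stronger.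
- Against: A6 is an aryl ester of a polyketo acid. A chain enol can lactonise onto the ester to a pyrone and expel ring B, and Claisen folding competes with the aldol mode.
- Against: assembling A6 by enolate acylations is hard to reconcile with an aryl ester.
- Against: after the key step both phenols of A5 must be methylated under base beside the aryl ester, the dioxolane removed and the benzyl group cleaved.
- Comparison: the chosen strategy uses two stable, isolable partners, a single late bond formation and one step after it.

Alternative 3: Ester and ketone carbonyls would be reconnected as the C2=C3 double bond of benzyl 4-[(4,6-dimethoxy-2-pentyl-1H-inden-3-yl)oxy]-2-methoxy-6-pentylbenzoate A8. Forward, ozonolysis cleaves the tetrasubstituted enol ether. C3 becomes the aryl ester carbonyl and C2 the ketone, which opens the five-membered ring to benzyl 4-{[2,4-dimethoxy-6-(2-oxoheptyl)benzoyl]oxy}-2-methoxy-6-pentylbenzoate A7.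
- For: both carbonyls appear at low temperature with no base and no acylation. On mildness of the ester-forming event this is at least as strong as the chosen step.
- Against: A8 requires 5,7-dimethoxy-2-pentylindan-1-one A9, the phenol A1, and the formation of a crowded tetrasubstituted aryl enol ether between them, for which no routine method exists. Indanone A9 would itself need a separate ring synthesis.
- Against: the oxidant must distinguish the enol ether from two electron-rich methoxyarenes, and the route is clearly longer.
- Comparison: the chosen strategy is convergent and uses standard fragment syntheses. Its coupling medium is also free of base once the carboxylate is consumed, which recovers much of the mildness that the formation of A7 offers.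

Key step: step 10

## Route

Step 1
Reactants: 1 hexanoyl chloride
Product: 2 N-methoxy-N-methylhexanamide
Conditions: MeNHOMe·HCl (1.1 equiv), pyridine (2.2 equiv), CH2Cl2, 0 °C to rt
Reagents that add atoms: N,O-dimethylhydroxylamine hydrochloride, CNOC.Cl
Why: Acyl substitution of the acid chloride by the hydroxylamine nitrogen (amide formation), with pyridine taking up both equivalents of HCl.

Step 2
Reactants: 3 methyl 2,4-dimethoxy-6-methylbenzoate; 2 N-methoxy-N-methylhexanamide
Product: 5 methyl 2,4-dimethoxy-6-(2-oxoheptyl)benzoate, via benzylic lithium species 4 (not isolated)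
Conditions: LiN(iPr)2 (1.1 equiv), THF, −78 °C; then 2 (1.2 equiv), −78 °C; sat. aq. NH4Cl, −78 °C to rt
Reagents that add atoms: none
Why: Lateral lithiation of an ortho-toluate followed by Weinreb ketone synthesis; the ester acidifies the methyl group, the two ortho substituents shield the ester from self-condensation, only a slight excess of base is used so that the amide is not enolised, and the chelated tetrahedral adduct of 2 persists until the cold quench, so neither over-addition nor enolate chemistry of the product can take place in the flask.

Step 3
Reactants: 5 methyl 2,4-dimethoxy-6-(2-oxoheptyl)benzoate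
Product: 6 2,4-dimethoxy-6-(2-oxoheptyl)benzoic acid
Conditions: KOH (5 equiv), EtOH/H2O 4:1, 80 °C; then 1 M HCl to pH 3, 0 °C
Reagents that add atoms: potassium hydroxide, [K+].[OH-]
Why: Ester saponification; the shielded ester can also be cleaved by attack of the neighbouring enolate oxygen, and hydroxide reopens any enol lactone formed in this way to the same keto carboxylate, which after cold acidification should be isolable as the open keto acid.

Step 4
Reactants: 7 2-methoxy-6-methylbenzoic acid
Product: 9 2-methoxy-6-pentylbenzoic acid, via dilithio dianion 8 (not isolated)
Conditions: LiN(iPr)2 (2.2 equiv), THF, −78 to 0 °C; then 1-bromobutane (1.2 equiv), −78 °C to rt; 1 M HCl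
Reagents that add atoms: 1-bromobutane, CCCCBr
Why: Lateral metalation of a lithium ortho-toluate and SN2 alkylation of the benzylic dianion; both positions ortho to the carboxylate are substituted, so the amide base removes a methyl proton, and the carbanion is far more nucleophilic than the carboxylate oxygen.

Step 5
Reactants: 9 2-methoxy-6-pentylbenzoic acid
Product: 10 tert-butyl 2-methoxy-6-pentylbenzoate
Conditions: tert-butyl 2,2,2-trichloroacetimidate (2 equiv), BF3·OEt2 (cat.), CH2Cl2/cyclohexane, rt
Reagents that add atoms: tert-butyl 2,2,2-trichloroacetimidate, CC(C)(C)OC(=N)C(Cl)(Cl)Cl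
Why: Acid-catalysed alkylative esterification with a trichloroacetimidate; the carboxyl oxygen captures the tert-butyl cation released from the activated imidate, so the crowded acyl carbon between the methoxy and pentyl groups is never attacked.

Step 6
Reactants: 10 tert-butyl 2-methoxy-6-pentylbenzoate
Product: 11 tert-butyl 2-methoxy-6-pentyl-4-(4,4,5,5-tetramethyl-1,3,2-dioxaborolan-2-yl)benzoate
Conditions: [Ir(OMe)(cod)]2 (1.5 mol %), 4,4'-di-tert-butyl-2,2'-bipyridine (3 mol %), B2pin2 (1.0 equiv), cyclohexane, 80 °C
Reagents that add atoms: bis(pinacolato)diboron, CC1(C)OB(OC1(C)C)B1OC(C)(C)C(C)(C)O1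
Why: Sterically governed iridium-catalysed aromatic C-H borylation; C4-H is the only ring hydrogen without an ortho substituent (C3-H adjoins the methoxy group and C5-H the pentyl chain), and ester-directed ortho borylation is excluded because both ortho positions are occupied.

Step 7
Reactants: 11 tert-butyl 2-methoxy-6-pentyl-4-(4,4,5,5-tetramethyl-1,3,2-dioxaborolan-2-yl)benzoate
Product: 12 tert-butyl 4-iodo-2-methoxy-6-pentylbenzoate
Conditions: CuI (10 mol %), 1,10-phenanthroline (20 mol %), KI (1.5 equiv), MeOH/H2O 4:1, air, 80 °C
Reagents that add atoms: potassium iodide, [K+].[I-]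
Why: Copper-mediated ipso-iododeboronation; the aryl group passes from boron to copper, aerobic oxidation and C-I reductive elimination place iodine on the carbon that carried boron, and the near-neutral aqueous methanol leaves the hindered tert-butyl ester untouched.

Step 8
Reactants: 12 tert-butyl 4-iodo-2-methoxy-6-pentylbenzoate
Product: 13 tert-butyl 4-(diacetoxyiodo)-2-methoxy-6-pentylbenzoate
Conditions: NaBO3·4H2O (10 equiv), AcOH, 45 °C
Reagents that add atoms: acetic acid, CC(=O)O
Why: Oxidation of an aryl iodide to a (diacetoxyiodo)arene by peracetic acid generated from perborate; the para ester slows the oxidation without preventing it, and acetic acid is too weak to ionise the tert-butyl ester.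

Step 9
Reactants: 13 tert-butyl 4-(diacetoxyiodo)-2-methoxy-6-pentylbenzoate; 14 1,3,5-trimethoxybenzene
Product: 16 [4-(tert-butoxycarbonyl)-3-methoxy-5-pentylphenyl](2,4,6-trimethoxyphenyl)iodonium tosylate, via hydroxy(tosyloxy)iodoarene 15 (not isolated)
Conditions: TsOH·H2O (1.0 equiv), MeCN, 0 °C, 10 min; then 14 (1.05 equiv), 0 °C to rt; trituration with Et2O
Reagents that add atoms: p-toluenesulfonic acid monohydrate, Cc1ccc(S(=O)(=O)O)cc1.O
Why: Ligand exchange of acetate for tosylate gives the strongly electrophilic hydroxy(tosyloxy)iodoarene, which the very electron-rich arene 14 attacks at iodine in an electrophilic aromatic substitution at its only kind of C-H; the single equivalent of sulfonic acid ends as the counter-ion, so the tert-butyl ester meets free strong acid only briefly at 0 °C, and the ring B carbon-iodine bond fixed in step 7 is carried through unchanged.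

Step 10
Reactants: 6 2,4-dimethoxy-6-(2-oxoheptyl)benzoic acid; 16 [4-(tert-butoxycarbonyl)-3-methoxy-5-pentylphenyl](2,4,6-trimethoxyphenyl)iodonium tosylate
Product: 19 tert-butyl 4-{[2,4-dimethoxy-6-(2-oxoheptyl)benzoyl]oxy}-2-methoxy-6-pentylbenzoate, via cesium carboxylate 17 (not isolated), via iodonium carboxylate 18 (not isolated)
Conditions: 6, Cs2CO3 (0.5 equiv), MeOH, rt, then evaporation and toluene azeotrope; 16 (1.1 equiv), toluene, 100 °C
Reagents that add atoms: none
Why: The step is a metal-free O-arylation of a carboxylate by a diaryliodonium salt, and its closest known reaction type is the aryl ester synthesis from carboxylic acids, 2,6-disubstituted benzoic acids included, and diaryliodonium salts. Half an equivalent of Cs2CO3 turns 6 into 17, which takes the place of tosylate on trivalent iodine and so forms the T-shaped aryl iodane carboxylate 18. Reductive ligand coupling through a three-centre transition state then forges the bond between the carboxylate oxygen and ring B C4, with 2-iodo-1,3,5-trimethoxybenzene as the leaving group. No ring is closed and no stereocenter is formed. The first selectivity needed is the choice of aryl group: negative charge builds up on the ipso carbon in the transition state, which the para ester of ring B stabilises and the three methoxy groups of the other aryl ligand disfavour, and ring B C4 has two ortho hydrogens, so the trimethoxyphenyl group should stay on iodine. The second is O- against C-arylation: carbonate ionises only the carboxylic acid, which is many pKa units more acidic than the ketone methylene, so no enolate is available, and tosylate is too poor a nucleophile to compete. Because the acyl carbon of ring A is never activated, its shielding by the C2 methoxy group and the C6 side chain does not matter and lactonisation by the ketone cannot start. Once the carboxylate is consumed the mixture contains no base, which protects the aryl ester of 19 from enolate-induced cleavage.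

Step 11
Reactants: 19 tert-butyl 4-{[2,4-dimethoxy-6-(2-oxoheptyl)benzoyl]oxy}-2-methoxy-6-pentylbenzoate
Product: 20 4-{[2,4-dimethoxy-6-(2-oxoheptyl)benzoyl]oxy}-2-methoxy-6-pentylbenzoic acid
Conditions: CF3CO2H/CH2Cl2 1:4, 0 °C to rt
Reagents that add atoms: none
Why: Acidolysis of the tert-butyl ester by alkyl-oxygen cleavage with loss of 2-methylpropene; the anhydrous acid offers no nucleophile for the aryl ester and leaves the ketone and methyl ethers alone, and the low temperature keeps acid-promoted enol lactonisation slow.

## Compound list

1 | hexanoyl chloride | CCCCCC(=O)Cl | starting material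
2 | N-methoxy-N-methylhexanamide | CCCCCC(=O)N(C)OC | intermediate
3 | methyl 2,4-dimethoxy-6-methylbenzoate | COc1cc(C)c(C(=O)OC)c(OC)c1 | starting material
4 | methyl 2-(lithiomethyl)-4,6-dimethoxybenzoate (not isolated) | [Li]Cc1cc(OC)cc(OC)c1C(=O)OC | intermediate
5 | methyl 2,4-dimethoxy-6-(2-oxoheptyl)benzoate | CCCCCC(=O)Cc1cc(OC)cc(OC)c1C(=O)OC | intermediate
6 | 2,4-dimethoxy-6-(2-oxoheptyl)benzoic acid | CCCCCC(=O)Cc1cc(OC)cc(OC)c1C(=O)O | intermediate
7 | 2-methoxy-6-methylbenzoic acid | COc1cccc(C)c1C(=O)O | starting material
8 | lithium 2-(lithiomethyl)-6-methoxybenzoate (not isolated) | [Li]Cc1cccc(OC)c1C(=O)O[Li] | intermediate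
9 | 2-methoxy-6-pentylbenzoic acid | CCCCCc1cccc(OC)c1C(=O)O | intermediate
10 | tert-butyl 2-methoxy-6-pentylbenzoate | CCCCCc1cccc(OC)c1C(=O)OC(C)(C)C | intermediate
11 | tert-butyl 2-methoxy-6-pentyl-4-(4,4,5,5-tetramethyl-1,3,2-dioxaborolan-2-yl)benzoate | CCCCCc1cc(B2OC(C)(C)C(C)(C)O2)cc(OC)c1C(=O)OC(C)(C)C | intermediate
12 | tert-butyl 4-iodo-2-methoxy-6-pentylbenzoate | CCCCCc1cc(I)cc(OC)c1C(=O)OC(C)(C)C | intermediate
13 | tert-butyl 4-(diacetoxyiodo)-2-methoxy-6-pentylbenzoate | CCCCCc1cc(I(OC(C)=O)OC(C)=O)cc(OC)c1C(=O)OC(C)(C)C | intermediate
14 | 1,3,5-trimethoxybenzene | COc1cc(OC)cc(OC)c1 | starting material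
15 | tert-butyl 4-[hydroxy(tosyloxy)iodo]-2-methoxy-6-pentylbenzoate (not isolated) | CCCCCc1cc(I(O)OS(=O)(=O)c2ccc(C)cc2)cc(OC)c1C(=O)OC(C)(C)C | intermediate
16 | [4-(tert-butoxycarbonyl)-3-methoxy-5-pentylphenyl](2,4,6-trimethoxyphenyl)iodonium tosylate | CCCCCc1cc([I+]c2c(OC)cc(OC)cc2OC)cc(OC)c1C(=O)OC(C)(C)C.Cc1ccc(S(=O)(=O)[O-])cc1 | intermediate
17 | cesium 2,4-dimethoxy-6-(2-oxoheptyl)benzoate (not isolated) | CCCCCC(=O)Cc1cc(OC)cc(OC)c1C(=O)[O-].[Cs+] | intermediate
18 | [4-(tert-butoxycarbonyl)-3-methoxy-5-pentylphenyl](2,4,6-trimethoxyphenyl)iodonium 2,4-dimethoxy-6-(2-oxoheptyl)benzoate, drawn as the aryl iodane carboxylate (not isolated) | CCCCCC(=O)Cc1cc(OC)cc(OC)c1C(=O)OI(c1cc(CCCCC)c(C(=O)OC(C)(C)C)c(OC)c1)c1c(OC)cc(OC)cc1OC | intermediate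
19 | tert-butyl 4-{[2,4-dimethoxy-6-(2-oxoheptyl)benzoyl]oxy}-2-methoxy-6-pentylbenzoate | CCCCCC(=O)Cc1cc(OC)cc(OC)c1C(=O)Oc1cc(CCCCC)c(C(=O)OC(C)(C)C)c(OC)c1 | intermediate
20 | 4-{[2,4-dimethoxy-6-(2-oxoheptyl)benzoyl]oxy}-2-methoxy-6-pentylbenzoic acid | CCCCCC(=O)Cc1cc(OC)cc(OC)c1C(=O)Oc1cc(CCCCC)c(C(=O)O)c(OC)c1 | target

## Step count and least certain steps

Total: 11 steps. Longest linear sequence: 8 steps (from 7 to 20 through steps 4 to 11). The ring A branch (steps 1 to 3) joins at step 10.

Step 10 (key step). The most likely failure is slow ligand coupling of the crowded, electron-rich carboxylate. Thermal breakdown of the iodonium species would then compete, with transfer of the wrong aryl group or arylation of tosylate. A second failure mode is enolisation of the benzylic ketone by residual base, followed by intramolecular attack on the new aryl ester and loss of ring B. The fallback keeps the same aryl C-O bond but replaces the iodane by a Chan-Lam-type copper coupling. It sets out from 11 and 6. The pinacol ester of 11 would be cleaved oxidatively with NaIO4 and NH4OAc in acetone/water to [4-(tert-butoxycarbonyl)-3-methoxy-5-pentylphenyl]boronic acid F1. Boronic acid F1 would then be coupled with 6 using Cu(OTf)2 and urea in ethyl acetate under air at 60 °C, where an aryl copper carboxylate undergoes C-O reductive elimination. This comes back to the route at 19.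

Step 3. Hydrolysis of the shielded, electron-rich ester may stall. Alternatively the enolate on the alkyl side of the ketone may attack the ester in a Claisen-type carbocyclisation under hot alkali. The fallback reverses the order of events and sets out from 3. The ester would be hydrolysed first, with KOH in DMSO/water at 110 °C and no ketone present, to 2,4-dimethoxy-6-methylbenzoic acid F2. Acid F2 would then be doubly deprotonated with LiN(iPr)2 (2.2 equiv) in THF and acylated at the benzylic carbon with 2. Acidic work-up would give the keto acid directly, so the route is rejoined at 6.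

Step 9. The tert-butyl group may be lost by acidolysis while free sulfonic acid is present. Electron transfer from the very electron-rich arene 14 to the trivalent iodine reagent may also compete with C-I bond formation. The fallback forms the aryl-iodine bond without any strong acid and sets out from 13. Condensation with 14 in 2,2,2-trifluoroethanol at rt should give [4-(tert-butoxycarbonyl)-3-methoxy-5-pentylphenyl](2,4,6-trimethoxyphenyl)iodonium acetate F3, since the fluoroalcohol activates the diacetate by hydrogen bonding. The acetate F3 would then undergo anion metathesis with aqueous NaOTs in CH2Cl2, which returns to the route at 16.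

Step 4. Lateral deprotonation of the lithium carboxylate may be incomplete, ring metalation next to the methoxy group may compete, or a second alkylation may follow. The fallback swaps steps 4 and 5 so that the carbanion is stabilised by an ester, and sets out from 7. Esterification with tert-butyl 2,2,2-trichloroacetimidate would give tert-butyl 2-methoxy-6-methylbenzoate F4. Lateral lithiation of F4 with LiN(iPr)2 in THF at −78 °C and alkylation with 1-iodobutane would then rejoin the route at 10.

Step 11. The acid may promote lactonisation of the ketone enol onto the aryl ester with expulsion of ring B, and the liberated tert-butyl cation may alkylate ring A. The fallback changes the ring B protecting group so that the last step is a neutral hydrogenolysis, and it sets out from 12. Acidolysis with CF3CO2H would give 4-iodo-2-methoxy-6-pentylbenzoic acid F5. Treatment of F5 with benzyl bromide and K2CO3 in DMF would give benzyl 4-iodo-2-methoxy-6-pentylbenzoate F6. Oxidation of F6 with mCPBA and TsOH·H2O in MeCN and condensation in the same flask with 14 would give {4-[(benzyloxy)carbonyl]-3-methoxy-5-pentylphenyl}(2,4,6-trimethoxyphenyl)iodonium tosylate F7; the benzyl ester tolerates these conditions. Coupling of F7 with 17 in toluene at 100 °C would give benzyl 4-{[2,4-dimethoxy-6-(2-oxoheptyl)benzoyl]oxy}-2-methoxy-6-pentylbenzoate F8. Hydrogenolysis of F8 with H2 over Pd/C in ethyl acetate would then lead to 20.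

## Further compounds

F1 | step 10 | [4-(tert-butoxycarbonyl)-3-methoxy-5-pentylphenyl]boronic acid | CCCCCc1cc(B(O)O)cc(OC)c1C(=O)OC(C)(C)C
F2 | step 3 | 2,4-dimethoxy-6-methylbenzoic acid | COc1cc(C)c(C(=O)O)c(OC)c1
F3 | step 9 | [4-(tert-butoxycarbonyl)-3-methoxy-5-pentylphenyl](2,4,6-trimethoxyphenyl)iodonium acetate | CCCCCc1cc([I+]c2c(OC)cc(OC)cc2OC)cc(OC)c1C(=O)OC(C)(C)C.CC(=O)[O-]
F4 | step 4 | tert-butyl 2-methoxy-6-methylbenzoate | COc1cccc(C)c1C(=O)OC(C)(C)C
F5 | step 11 | 4-iodo-2-methoxy-6-pentylbenzoic acid | CCCCCc1cc(I)cc(OC)c1C(=O)O
F6 | step 11 | benzyl 4-iodo-2-methoxy-6-pentylbenzoate | CCCCCc1cc(I)cc(OC)c1C(=O)OCc1ccccc1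
F7 | step 11 | {4-[(benzyloxy)carbonyl]-3-methoxy-5-pentylphenyl}(2,4,6-trimethoxyphenyl)iodonium tosylate | CCCCCc1cc([I+]c2c(OC)cc(OC)cc2OC)cc(OC)c1C(=O)OCc1ccccc1.Cc1ccc(S(=O)(=O)[O-])cc1
F8 | step 11 | benzyl 4-{[2,4-dimethoxy-6-(2-oxoheptyl)benzoyl]oxy}-2-methoxy-6-pentylbenzoate | CCCCCC(=O)Cc1cc(OC)cc(OC)c1C(=O)Oc1cc(CCCCC)c(C(=O)OCc2ccccc2)c(OC)c1
A1 | alternative 1 | benzyl 4-hydroxy-2-methoxy-6-pentylbenzoate | CCCCCc1cc(O)cc(OC)c1C(=O)OCc1ccccc1
A2 | alternative 1 | 1,1-dimethoxy-3-(trimethylsilyloxy)buta-1,3-diene | COC(OC)=CC(=C)O[Si](C)(C)C
A3 | alternative 1 | benzyl oct-2-ynoate | CCCCCC#CC(=O)OCc1ccccc1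
A4 | alternative 1 | 6,8-dimethoxy-3-pentyl-1H-isochromen-1-one | CCCCCc1cc2cc(OC)cc(OC)c2c(=O)o1
A5 | alternative 2 | benzyl 4-({2,4-dihydroxy-6-[(2-pentyl-1,3-dioxolan-2-yl)methyl]benzoyl}oxy)-2-methoxy-6-pentylbenzoate | CCCCCC1(OCCO1)Cc1cc(O)cc(O)c1C(=O)Oc1cc(CCCCC)c(C(=O)OCc2ccccc2)c(OC)c1
A6 | alternative 2 | benzyl 2-methoxy-6-pentyl-4-{[3,5,7-trioxo-8-(2-pentyl-1,3-dioxolan-2-yl)octanoyl]oxy}benzoate | CCCCCC1(OCCO1)CC(=O)CC(=O)CC(=O)CC(=O)Oc1cc(CCCCC)c(C(=O)OCc2ccccc2)c(OC)c1
A7 | alternative 3 | benzyl 4-{[2,4-dimethoxy-6-(2-oxoheptyl)benzoyl]oxy}-2-methoxy-6-pentylbenzoate | CCCCCC(=O)Cc1cc(OC)cc(OC)c1C(=O)Oc1cc(CCCCC)c(C(=O)OCc2ccccc2)c(OC)c1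
A8 | alternative 3 | benzyl 4-[(4,6-dimethoxy-2-pentyl-1H-inden-3-yl)oxy]-2-methoxy-6-pentylbenzoate | CCCCCC1=C(Oc2cc(CCCCC)c(C(=O)OCc3ccccc3)c(OC)c2)c2c(OC)cc(OC)cc2C1
A9 | alternative 3 | 5,7-dimethoxy-2-pentylindan-1-one (racemic) | CCCCCC1Cc2cc(OC)cc(OC)c2C1=O
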